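**Plan**
1. Retrosynthesis: remove the benzyl and methoxymethyl (MOM) ethers; cut the flavan pyran ring at C4–C4a and take the C3 carbinol back to a ketone, which leads to an aryl 1-arylpropargyl ether; cut that ether at O1–C2; cut the flavone C3–aryl bond.
2. Forward: 3-iodination of tri-O-benzylapigenin; Negishi coupling with the arylzinc from a phloroglucinol bis-MOM/TIPS ether (flavone C3–flavan C6 bond); desilylation; Mitsunobu etherification of the freed O1–H with a racemic 1-arylpropargyl alcohol (O1–C2 bond).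
3. Ring order: after the coupling every ring except the flavan pyran ring is in place. That ring (O1, C2, C3, C4, C4a, C8a) is closed last, by gold-catalysed alkyne oxidation and attack of C4a on the α-oxo carbene, and the resulting chroman-3-one is reduced in the same flask.
4. Enabling feature: in ring A of the flavan unit C6 carries the flavone and C8a–O1 lies para to it, so the two carbons ortho to O1 (the later C4a and C8) are equivalent and closure can only give the 6-linked skeleton. C2 lies between O1, the aryl ring and the C3 carbonyl and is therefore configurationally labile.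
5. Stereochemistry: nothing is set before the key step. Transfer hydrogenation with an (R,R)-TsDPEN ruthenium catalyst under dynamic kinetic resolution sets C3 (R) by catalyst control and C2 (R) through the cis-selective reduction of the equilibrating ketone.

Key step: step 9

Assumption 1: the target SMILES defines no descriptor for the hindered flavone–aryl axis, so this axis is treated as equilibrating and rotamers of 10–19 are not counted as separate compounds.
Assumption 2: the sense of induction in step 9 is assigned from the usual model for TsDPEN–ruthenium hydrides, with the C2 side of the ketone in the place of the aryl group of an aryl ketone; this calls for the (R,R) ligand, and the (S,S) complex would be used instead if the sense proves opposite.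

Step 1
Reactants: 1 apigenin (5,7-dihydroxy-2-(4-hydroxyphenyl)-4H-chromen-4-one)
Product: 2 5,7-bis(benzyloxy)-2-[4-(benzyloxy)phenyl]-4H-chromen-4-one
Conditions: BnBr (excess), K2CO3, Bu4NI (cat.), DMF, 80 °C
Reagents that add atoms: benzyl bromide, BrCc1ccccc1
Why: Williamson etherification of the three phenols; the hydrogen-bonded 5-OH reacts last, hence the excess of reagent and the heating.

Step 2
Reactants: 2 5,7-bis(benzyloxy)-2-[4-(benzyloxy)phenyl]-4H-chromen-4-one
Product: 4 5,7-bis(benzyloxy)-2-[4-(benzyloxy)phenyl]-3-iodo-4H-chromen-4-one, via 3-lithiochromone 3 (not isolated)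
Conditions: LDA, THF, −78 °C; then I2, −78 °C to rt
Reagents that add atoms: iodine, II
Why: Deprotonation of the only vinylic C–H next to the chromone carbonyl and iodine quench, a known lithiation–iodination of alkoxyflavones that avoids electrophilic attack on the electron-rich benzene rings.

Step 3
Reactants: 5 phloroglucinol (benzene-1,3,5-triol)
Product: 6 3,5-bis(methoxymethoxy)phenol
Conditions: NaH (2 equiv), MOMCl (2 equiv), DMF, 0 °C
Reagents that add atoms: chloromethyl methyl ether, COCCl
Why: O-alkylation stopped at the bis-ether by stoichiometry; the three hydroxyls are equivalent, so only one bis-ether can form and the mono- and tris-ethers are removed by chromatography.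

Step 4
Reactants: 6 3,5-bis(methoxymethoxy)phenol
Product: 7 [3,5-bis(methoxymethoxy)phenoxy]tri(propan-2-yl)silane
Conditions: TIPSCl, imidazole, DMF, rt
Reagents that add atoms: chlorotri(propan-2-yl)silane, CC(C)[Si](Cl)(C(C)C)C(C)C
Why: Silylation of the remaining phenol; the bulky TIPS ether withstands n-BuLi, shields its own ortho positions and marks the oxygen that becomes O1.

Step 5
Reactants: 7 [3,5-bis(methoxymethoxy)phenoxy]tri(propan-2-yl)silane; 4 5,7-bis(benzyloxy)-2-[4-(benzyloxy)phenyl]-3-iodo-4H-chromen-4-one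
Product: 10 5,7-bis(benzyloxy)-2-[4-(benzyloxy)phenyl]-3-{2,6-bis(methoxymethoxy)-4-[tri(propan-2-yl)silyloxy]phenyl}-4H-chromen-4-one, via aryllithium 8 (not isolated), via arylzinc chloride 9 (not isolated)
Conditions: n-BuLi, THF, 0 °C; ZnCl2, 0 °C to rt; then 4, Pd2(dba)3 (cat.), RuPhos (cat.), THF/NMP, 70 °C
Reagents that add atoms: none
Why: Directed ortho-metalation at the carbon between the two MOM ethers (doubly chelated, remote from TIPS), transmetalation to zinc and Negishi coupling with the 3-iodochromone at zerovalent palladium; a bulky dialkylbiarylphosphine is the established ligand type for tetra-ortho-substituted couplings.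

Step 6
Reactants: 10 5,7-bis(benzyloxy)-2-[4-(benzyloxy)phenyl]-3-{2,6-bis(methoxymethoxy)-4-[tri(propan-2-yl)silyloxy]phenyl}-4H-chromen-4-one
Product: 11 5,7-bis(benzyloxy)-2-[4-(benzyloxy)phenyl]-3-[4-hydroxy-2,6-bis(methoxymethoxy)phenyl]-4H-chromen-4-one
Conditions: Bu4NF, AcOH, THF, 0 °C
Reagents that add atoms: none
Why: Fluoride cleaves the aryl silyl ether selectively and frees only the oxygen para to the flavone; MOM and benzyl ethers are inert and the acetic acid buffer keeps the phenoxide from side reactions.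

Step 7
Reactants: 12 4-(benzyloxy)benzaldehyde; 13 ethynylmagnesium bromide
Product: 14 rac-1-[4-(benzyloxy)phenyl]prop-2-yn-1-ol
Conditions: THF, 0 °C; then H2O
Reagents that add atoms: none
Why: Grignard 1,2-addition of the acetylide to the aldehyde; the racemic carbinol is sufficient because this carbon (the later C2) is equilibrated in step 9.

Step 8
Reactants: 11 5,7-bis(benzyloxy)-2-[4-(benzyloxy)phenyl]-3-[4-hydroxy-2,6-bis(methoxymethoxy)phenyl]-4H-chromen-4-one; 14 rac-1-[4-(benzyloxy)phenyl]prop-2-yn-1-ol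
Product: 15 rac-5,7-bis(benzyloxy)-2-[4-(benzyloxy)phenyl]-3-[4-({1-[4-(benzyloxy)phenyl]prop-2-yn-1-yl}oxy)-2,6-bis(methoxymethoxy)phenyl]-4H-chromen-4-one
Conditions: PPh3, DIAD, THF, 0 °C to rt
Reagents that add atoms: none
Why: Mitsunobu etherification of the unhindered, sufficiently acidic phenol with a secondary propargylic alcohol forms O1–C2 under neutral conditions; the configuration of the ether carbon does not matter.

Step 9
Reactants: 15 rac-5,7-bis(benzyloxy)-2-[4-(benzyloxy)phenyl]-3-[4-({1-[4-(benzyloxy)phenyl]prop-2-yn-1-yl}oxy)-2,6-bis(methoxymethoxy)phenyl]-4H-chromen-4-one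
Product: 17 5,7-bis(benzyloxy)-2-[4-(benzyloxy)phenyl]-3-{(2R,3R)-2-[4-(benzyloxy)phenyl]-3-hydroxy-5,7-bis(methoxymethoxy)-3,4-dihydro-2H-chromen-6-yl}-4H-chromen-4-one, via racemic flavan-3-one 16 (not isolated)
Conditions: (Me4tBuXPhos)AuNTf2 (cat.), 2,6-dichloropyridine N-oxide, DCE, rt; then RuCl[(R,R)-TsDPEN](p-cymene) (cat.), HCO2H/Et3N (5:2), 35 °C, argon, same flask
Reagents that add atoms: 2,6-dichloropyridine N-oxide, [O-][n+]1c(Cl)cccc1Cl
Why: Proposed new method: the cationic monovalent gold complex activates the terminal alkyne, the N-oxide transfers oxygen to the internal carbon (the later C3), and the α-oxo gold carbene at the terminal carbon (the later C4) is attacked by the ortho carbon C4a of the phloroglucinol ether in an electrophilic aromatic substitution that is 6-endo with respect to the C4a=C8a bond and closes the pyran ring as chroman-3-one 16, the closest known reaction being the gold-catalysed oxidation of aryl propargyl ethers to chroman-3-ones. This closure needs no regiocontrol, because O1 is para to the flavone-bearing C6 and its two ortho CH positions are equivalent, while the bulky phosphine and the N-oxide are there to let oxidation outrun direct hydroarylation to a 2H-chromene. In 16 the C2–H is benzylic, α to oxygen and α to the carbonyl, so the two C2 epimers should interconvert through the enol under triethylamine faster than either is reduced. The ruthenium hydride then reduces only the epimer whose carbonyl face matches the (R,R) ligand and delivers hydride anti to the pseudo-equatorial C2 aryl group, so that C3 (R) is set by the catalyst and C2 (R) by the cis preference of the reduction coupled to the epimerisation, which funnels both enantiomers of 15 and 16 into the (2R,3R) alcohol. The closest known reactions for this half are the transfer-hydrogenative dynamic kinetic resolutions of 2-arylcycloalkanones and 3-arylchroman-4-ones to cis alcohols, and what is new is the 2-aryl-2-aryloxy ketone of the chroman-3-one type and the telescoping with the gold stage. The tetrasubstituted chromone carbonyl, a vinylogous ester, and the benzyl and MOM ethers are not expected to react.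

Step 10
Reactants: 17 5,7-bis(benzyloxy)-2-[4-(benzyloxy)phenyl]-3-{(2R,3R)-2-[4-(benzyloxy)phenyl]-3-hydroxy-5,7-bis(methoxymethoxy)-3,4-dihydro-2H-chromen-6-yl}-4H-chromen-4-one
Product: 18 5,7-bis(benzyloxy)-2-[4-(benzyloxy)phenyl]-3-{(2R,3R)-2-[4-(benzyloxy)phenyl]-3,5,7-trihydroxy-3,4-dihydro-2H-chromen-6-yl}-4H-chromen-4-one
Conditions: ZnBr2, n-PrSH, CH2Cl2, 0 °C
Reagents that add atoms: none
Why: Lewis acid and thiol cleave the two aryl MOM ethers quickly at low temperature; the thiol captures the methoxymethyl cation, so the electron-rich ring and the benzylic C2–O1 bond are not exposed to strong protic acid and both stereocentres stay untouched.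

Step 11
Reactants: 18 5,7-bis(benzyloxy)-2-[4-(benzyloxy)phenyl]-3-{(2R,3R)-2-[4-(benzyloxy)phenyl]-3,5,7-trihydroxy-3,4-dihydro-2H-chromen-6-yl}-4H-chromen-4-one
Product: 19 5,7-dihydroxy-2-(4-hydroxyphenyl)-3-[(2R,3R)-3,5,7-trihydroxy-2-(4-hydroxyphenyl)-3,4-dihydro-2H-chromen-6-yl]-4H-chromen-4-one (CNP0222954.1)
Conditions: H2 (1 atm), Pd(OH)2/C, THF/MeOH, rt
Reagents that add atoms: none
Why: Neutral hydrogenolysis of the four benzyl ethers, as used for benzylated flavan-3-ols; the cyclic benzylic ether C2–O1 and the tetrasubstituted chromone double bond are expected to survive, and no acid or base is present that could epimerise C2.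

**Compound list**
1 | apigenin, 5,7-dihydroxy-2-(4-hydroxyphenyl)-4H-chromen-4-one | O=c1cc(-c2ccc(O)cc2)oc2cc(O)cc(O)c12 | starting material
2 | 5,7-bis(benzyloxy)-2-[4-(benzyloxy)phenyl]-4H-chromen-4-one | O=c1cc(-c2ccc(OCc3ccccc3)cc2)oc2cc(OCc3ccccc3)cc(OCc3ccccc3)c12 | intermediate
3 | [5,7-bis(benzyloxy)-2-[4-(benzyloxy)phenyl]-4-oxo-4H-chromen-3-yl]lithium | [Li]c1c(-c2ccc(OCc3ccccc3)cc2)oc2cc(OCc3ccccc3)cc(OCc3ccccc3)c2c1=O | intermediate
4 | 5,7-bis(benzyloxy)-2-[4-(benzyloxy)phenyl]-3-iodo-4H-chromen-4-one | O=c1c(I)c(-c2ccc(OCc3ccccc3)cc2)oc2cc(OCc3ccccc3)cc(OCc3ccccc3)c12 | intermediate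
5 | phloroglucinol, benzene-1,3,5-triol | Oc1cc(O)cc(O)c1 | starting material
6 | 3,5-bis(methoxymethoxy)phenol | COCOc1cc(O)cc(OCOC)c1 | intermediate
7 | [3,5-bis(methoxymethoxy)phenoxy]tri(propan-2-yl)silane | COCOc1cc(OCOC)cc(O[Si](C(C)C)(C(C)C)C(C)C)c1 | intermediate
8 | {2,6-bis(methoxymethoxy)-4-[tri(propan-2-yl)silyloxy]phenyl}lithium | [Li]c1c(OCOC)cc(O[Si](C(C)C)(C(C)C)C(C)C)cc1OCOC | intermediate
9 | chloro{2,6-bis(methoxymethoxy)-4-[tri(propan-2-yl)silyloxy]phenyl}zinc | Cl[Zn]c1c(OCOC)cc(O[Si](C(C)C)(C(C)C)C(C)C)cc1OCOC | intermediate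
10 | 5,7-bis(benzyloxy)-2-[4-(benzyloxy)phenyl]-3-{2,6-bis(methoxymethoxy)-4-[tri(propan-2-yl)silyloxy]phenyl}-4H-chromen-4-one | O=c1c(-c2c(OCOC)cc(O[Si](C(C)C)(C(C)C)C(C)C)cc2OCOC)c(-c2ccc(OCc3ccccc3)cc2)oc2cc(OCc3ccccc3)cc(OCc3ccccc3)c12 | intermediate
11 | 5,7-bis(benzyloxy)-2-[4-(benzyloxy)phenyl]-3-[4-hydroxy-2,6-bis(methoxymethoxy)phenyl]-4H-chromen-4-one | O=c1c(-c2c(OCOC)cc(O)cc2OCOC)c(-c2ccc(OCc3ccccc3)cc2)oc2cc(OCc3ccccc3)cc(OCc3ccccc3)c12 | intermediate
12 | 4-(benzyloxy)benzaldehyde | O=Cc1ccc(OCc2ccccc2)cc1 | starting material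
13 | ethynylmagnesium bromide | C#C[Mg]Br | starting material
14 | rac-1-[4-(benzyloxy)phenyl]prop-2-yn-1-ol | C#CC(O)c1ccc(OCc2ccccc2)cc1 | intermediate
15 | rac-5,7-bis(benzyloxy)-2-[4-(benzyloxy)phenyl]-3-[4-({1-[4-(benzyloxy)phenyl]prop-2-yn-1-yl}oxy)-2,6-bis(methoxymethoxy)phenyl]-4H-chromen-4-one | O=c1c(-c2c(OCOC)cc(OC(C#C)c3ccc(OCc4ccccc4)cc3)cc2OCOC)c(-c2ccc(OCc3ccccc3)cc2)oc2cc(OCc3ccccc3)cc(OCc3ccccc3)c12 | intermediate
16 | rac-5,7-bis(benzyloxy)-2-[4-(benzyloxy)phenyl]-3-{2-[4-(benzyloxy)phenyl]-5,7-bis(methoxymethoxy)-3-oxo-3,4-dihydro-2H-chromen-6-yl}-4H-chromen-4-one | O=c1c(-c2c(OCOC)cc3c(c2OCOC)CC(=O)C(c2ccc(OCc4ccccc4)cc2)O3)c(-c2ccc(OCc3ccccc3)cc2)oc2cc(OCc3ccccc3)cc(OCc3ccccc3)c12 | intermediate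
17 | 5,7-bis(benzyloxy)-2-[4-(benzyloxy)phenyl]-3-{(2R,3R)-2-[4-(benzyloxy)phenyl]-3-hydroxy-5,7-bis(methoxymethoxy)-3,4-dihydro-2H-chromen-6-yl}-4H-chromen-4-one | O=c1c(-c2c(OCOC)cc3c(c2OCOC)C[C@@H](O)[C@@H](c2ccc(OCc4ccccc4)cc2)O3)c(-c2ccc(OCc3ccccc3)cc2)oc2cc(OCc3ccccc3)cc(OCc3ccccc3)c12 | intermediate
18 | 5,7-bis(benzyloxy)-2-[4-(benzyloxy)phenyl]-3-{(2R,3R)-2-[4-(benzyloxy)phenyl]-3,5,7-trihydroxy-3,4-dihydro-2H-chromen-6-yl}-4H-chromen-4-one | O=c1c(-c2c(O)cc3c(c2O)C[C@@H](O)[C@@H](c2ccc(OCc4ccccc4)cc2)O3)c(-c2ccc(OCc3ccccc3)cc2)oc2cc(OCc3ccccc3)cc(OCc3ccccc3)c12 | intermediate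
19 | 5,7-dihydroxy-2-(4-hydroxyphenyl)-3-[(2R,3R)-3,5,7-trihydroxy-2-(4-hydroxyphenyl)-3,4-dihydro-2H-chromen-6-yl]-4H-chromen-4-one | O=c1c(-c2c(O)cc3c(c2O)C[C@@H](O)[C@@H](c2ccc(O)cc2)O3)c(-c2ccc(O)cc2)oc2cc(O)cc(O)c12 | target

**Step count**
Total steps: 11. Longest linear sequence: 8 steps (steps 1, 2, 5, 6, 8, 9, 10, 11 from apigenin; equally steps 3, 4, 5, 6, 8, 9, 10, 11 from phloroglucinol).

**Steps most likely to fail**

Step 9 (bears the label). The gold carbene may never form cleanly: direct hydroarylation of the alkyne to a 2H-chromene or ionisation of the doubly activated propargylic C–O bond can compete. In the second stage, epimerisation at C2 may be slower than reduction, or hydride may be delivered syn to the aryl group, so that enantiomeric purity or the cis outcome is lost. The fallback uses known chemistry and sets out from 15. The gold stage is run alone and the racemic ketone 16 is isolated under argon. Reduction with LiBH(sec-Bu)3 in THF at −78 °C, the bulky-hydride reduction used to turn flavan-3-ones into 2,3-cis flavan-3-ols, should give the racemic cis alcohol, that is 17 together with its (2S,3S) enantiomer F1. Preparative HPLC on a chiral stationary phase separates 17 from the enantiomer F1, and the route is rejoined at 17. If the gold stage itself is the failing part, 16 is reached by the diazoketone sequence described under step 8.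

Step 5. Transmetalation and reductive elimination at a carbon that becomes tetra-ortho-substituted may be slow, so that protonation of the arylzinc back to 7 and loss of iodine from 4 take over. The fallback reverses the roles of the partners and sets out from 7 and 4. Compound 7 is lithiated as in step 5 and the aryllithium 8 is quenched with I2 to give 2-iodo-1,3-bis(methoxymethoxy)-5-[tri(propan-2-yl)silyloxy]benzene F2. Compound 4 is treated with Zn dust and LiCl in THF to give the chromon-3-ylzinc iodide F3. Coupling of F2 with F3 (Pd2(dba)3, SPhos, THF, 60 °C) lets the hindered electron-rich ring enter by oxidative addition and the smaller zinc reagent by transmetalation, and comes back to the route at 10.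

Step 8. The activated oxyphosphonium ion of 14 (4-alkoxybenzylic and propargylic) may ionise to a cation that alkylates a ring carbon of the electron-rich phenol or collapses to allenic products instead of the O-ether. The fallback avoids any cationic electrophile and sets out from 11. Diazo transfer (4-acetamidobenzenesulfonyl azide, DBU, MeCN) onto commercial methyl 2-[4-(benzyloxy)phenyl]acetate gives methyl 2-[4-(benzyloxy)phenyl]-2-diazoacetate F4. Rh2(OAc)4-catalysed O–H insertion of F4 into the phenol 11 gives the α-aryloxy ester F5. LiOH in THF/H2O at 0 °C gives the acid F6, oxalyl chloride gives the acid chloride F7, and Me3SiCHN2 gives the diazoketone F8. Rh2(OAc)4 in CH2Cl2 then closes the ring by carbenoid aromatic substitution, the classical route to chroman-3-ones, and the route is rejoined at 16, which is reduced as in the second stage of step 9.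

**Further compounds**
F1 | step 9 | 5,7-bis(benzyloxy)-2-[4-(benzyloxy)phenyl]-3-{(2S,3S)-2-[4-(benzyloxy)phenyl]-3-hydroxy-5,7-bis(methoxymethoxy)-3,4-dihydro-2H-chromen-6-yl}-4H-chromen-4-one (enantiomer of 17) | O=c1c(-c2c(OCOC)cc3c(c2OCOC)C[C@H](O)[C@H](c2ccc(OCc4ccccc4)cc2)O3)c(-c2ccc(OCc3ccccc3)cc2)oc2cc(OCc3ccccc3)cc(OCc3ccccc3)c12
F2 | step 5 | 2-iodo-1,3-bis(methoxymethoxy)-5-[tri(propan-2-yl)silyloxy]benzene | Ic1c(OCOC)cc(O[Si](C(C)C)(C(C)C)C(C)C)cc1OCOC
F3 | step 5 | [5,7-bis(benzyloxy)-2-[4-(benzyloxy)phenyl]-4-oxo-4H-chromen-3-yl]zinc iodide | I[Zn]c1c(-c2ccc(OCc3ccccc3)cc2)oc2cc(OCc3ccccc3)cc(OCc3ccccc3)c2c1=O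
F4 | step 8 | methyl 2-[4-(benzyloxy)phenyl]-2-diazoacetate | COC(=O)C(=[N+]=[N-])c1ccc(OCc2ccccc2)cc1
F5 | step 8 | rac-methyl 2-[4-(benzyloxy)phenyl]-2-{4-[5,7-bis(benzyloxy)-2-[4-(benzyloxy)phenyl]-4-oxo-4H-chromen-3-yl]-3,5-bis(methoxymethoxy)phenoxy}acetate | O=c1c(-c2c(OCOC)cc(OC(C(=O)OC)c3ccc(OCc4ccccc4)cc3)cc2OCOC)c(-c2ccc(OCc3ccccc3)cc2)oc2cc(OCc3ccccc3)cc(OCc3ccccc3)c12
F6 | step 8 | rac-2-[4-(benzyloxy)phenyl]-2-{4-[5,7-bis(benzyloxy)-2-[4-(benzyloxy)phenyl]-4-oxo-4H-chromen-3-yl]-3,5-bis(methoxymethoxy)phenoxy}acetic acid | O=c1c(-c2c(OCOC)cc(OC(C(=O)O)c3ccc(OCc4ccccc4)cc3)cc2OCOC)c(-c2ccc(OCc3ccccc3)cc2)oc2cc(OCc3ccccc3)cc(OCc3ccccc3)c12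
F7 | step 8 | rac-2-[4-(benzyloxy)phenyl]-2-{4-[5,7-bis(benzyloxy)-2-[4-(benzyloxy)phenyl]-4-oxo-4H-chromen-3-yl]-3,5-bis(methoxymethoxy)phenoxy}acetyl chloride | O=c1c(-c2c(OCOC)cc(OC(C(=O)Cl)c3ccc(OCc4ccccc4)cc3)cc2OCOC)c(-c2ccc(OCc3ccccc3)cc2)oc2cc(OCc3ccccc3)cc(OCc3ccccc3)c12
F8 | step 8 | rac-5,7-bis(benzyloxy)-2-[4-(benzyloxy)phenyl]-3-[4-({1-[4-(benzyloxy)phenyl]-3-diazo-2-oxopropyl}oxy)-2,6-bis(methoxymethoxy)phenyl]-4H-chromen-4-one | O=c1c(-c2c(OCOC)cc(OC(C(=O)C=[N+]=[N-])c3ccc(OCc4ccccc4)cc3)cc2OCOC)c(-c2ccc(OCc3ccccc3)cc2)oc2cc(OCc3ccccc3)cc(OCc3ccccc3)c12
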